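**Plan**

- Feature: the central ring (ring B) has oxygen on three alternating carbons and an acetyl group on the carbon between two of them. The C–OH carbon between the acetyl-bearing carbon and the carbon holding the ring A methylene can therefore come from carbon monoxide, and the acetyl group from a propargylic acetate that shifts onto the neighbouring oxygen-bearing carbon.
- Retrosynthesis: first the ring B C–acetyl bond is cut back to an aryl acetate (Fries). Then both ring B bonds to that C–OH carbon are cut, giving CO and a 3-acetoxy-4-benzyloxy-1,4-enyne that carries both arylmethyl arms. Then come the alkynyl–carbinol bond, the enol ether C=C bond, the phosphonate carbon–carbinol bond, the aryl–allyl bonds and the aryl–butanoyl bonds.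
- Forward: rings A and C come from 2-methylphloroglucinol and are each taken to an arylacetaldehyde. The ring C aldehyde becomes an alpha-benzyloxy ketophosphonate, which is joined to the ring A aldehyde, ethynylated and acetylated. Ring B is the only ring built, last, by rhodium-catalysed carbonylative (5+1) benzannulation; hydrogenolysis and the acetyl shift finish the route.
- Stereochemistry: the target has no stereocentre. The racemic carbinol centre and the Z enol ether of the enyne are both lost when ring B aromatises.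

Key step: step 17

Remark on the chemistry: ring B of the target is symmetric about the axis through its acetyl-bearing carbon and the opposite C–OH carbon, so either arm may sit on the carbinol carbon of the enyne; the ring C arm is placed there. Diethyl [(benzyloxy)methyl]phosphonate 17 is taken to be a catalogue compound.

**Route**

Step 1
Reactants: 1 2-methylphloroglucinol; 2 butanoyl chloride
Product: 3 1-(2,4,6-trihydroxy-3-methylphenyl)butan-1-one
Conditions: AlCl3 (4 equiv), PhNO2, 0 to 60 °C; then ice-water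
Reagents that add atoms: none
Why: Friedel–Crafts acylation at either of the two equivalent free ring carbons should stop after one acyl group, because the product is deactivated as its aluminium chelate.

Step 2
Reactants: 3 1-(2,4,6-trihydroxy-3-methylphenyl)butan-1-one
Product: 4 1-(2,6-dihydroxy-4-methoxy-3-methylphenyl)butan-1-one (aspidinol)
Conditions: Me2SO4 (1.0 equiv), K2CO3 (1.0 equiv), acetone, 0 °C to rt
Reagents that add atoms: dimethyl sulfate, COS(=O)(=O)OC
Why: Williamson O-methylation under weak base should select the hydroxyl para to the butanoyl group, which is the most acidic and the only one unable to chelate the carbonyl, and the hard electrophile limits C-methylation.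

Step 3
Reactants: 4 aspidinol
Product: 5 1-[2,6-bis(benzyloxy)-4-methoxy-3-methylphenyl]butan-1-one
Conditions: BnBr (3 equiv), K2CO3 (4 equiv), DMF, 70 °C
Reagents that add atoms: benzyl bromide, BrCc1ccccc1
Why: Williamson etherification in a dipolar solvent with heating should benzylate both hydroxyls flanking the carbonyl, the chelated one more slowly.

Step 4
Reactants: 5 1-[2,6-bis(benzyloxy)-4-methoxy-3-methylphenyl]butan-1-one
Product: 6 1-[2,6-bis(benzyloxy)-3-bromo-4-methoxy-5-methylphenyl]butan-1-one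
Conditions: NBS (1.05 equiv), MeCN, 0 °C to rt, dark
Reagents that add atoms: N-bromosuccinimide, O=C1CCC(=O)N1Br
Why: electrophilic aromatic bromination can only take the single unsubstituted ring carbon, which is activated by two ortho oxygens and one para oxygen, while the benzyl rings are far less reactive and no radical initiator is present.

Step 5
Reactants: 6 1-[2,6-bis(benzyloxy)-3-bromo-4-methoxy-5-methylphenyl]butan-1-one; 7 allyltributylstannane
Product: 8 1-[2,6-bis(benzyloxy)-4-methoxy-3-methyl-5-(prop-2-en-1-yl)phenyl]butan-1-one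
Conditions: Pd(P(t-Bu)3)2 (5 mol%), CsF (2 equiv), 1,4-dioxane, 90 °C
Reagents that add atoms: none
Why: Stille cross-coupling with a bulky electron-rich phosphine on zerovalent palladium should insert into the crowded, electron-rich aryl bromide, with fluoride speeding transmetalation and the ketone and ethers inert.

Step 6
Reactants: 8 1-[2,6-bis(benzyloxy)-4-methoxy-3-methyl-5-(prop-2-en-1-yl)phenyl]butan-1-one
Product: 10 2-[2,4-bis(benzyloxy)-3-butanoyl-6-methoxy-5-methylphenyl]acetaldehyde (aldehyde A), via diol 9 (not isolated)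
Conditions: OsO4 (2 mol%), NaIO4 (4 equiv), 2,6-lutidine, 1,4-dioxane/H2O 3:1, rt
Reagents that add atoms: OsO4 (catalytic), O=[Os](=O)(=O)=O; NaIO4, [Na+].[O-]I(=O)(=O)=O
Why: Lemieux–Johnson oxidation (osmium-catalysed dihydroxylation of the terminal alkene, then periodate cleavage of diol 9) should give the arylacetaldehyde without touching the arene, and 2,6-lutidine suppresses over-oxidation.

Step 7
Reactants: 3 1-(2,4,6-trihydroxy-3-methylphenyl)butan-1-one
Product: 11 1-[4,6-bis(benzyloxy)-2-hydroxy-3-methylphenyl]butan-1-one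
Conditions: BnBr (2.05 equiv), K2CO3 (2.2 equiv), acetone, reflux
Reagents that add atoms: benzyl bromide, BrCc1ccccc1
Why: Williamson etherification with two equivalents should alkylate the para hydroxyl and the less hindered ortho hydroxyl, leaving the hydroxyl between methyl and butanoyl as the chelated phenol.

Step 8
Reactants: 11 1-[4,6-bis(benzyloxy)-2-hydroxy-3-methylphenyl]butan-1-one
Product: 12 1-[4,6-bis(benzyloxy)-2-methoxy-3-methylphenyl]butan-1-one
Conditions: MeI (3 equiv), K2CO3 (2 equiv), DMF, 50 °C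
Reagents that add atoms: iodomethane, CI
Why: Williamson methylation of the one remaining phenol has no competing site and needs only excess reagent in a dipolar solvent to overcome chelation.

Step 9
Reactants: 12 1-[4,6-bis(benzyloxy)-2-methoxy-3-methylphenyl]butan-1-one
Product: 13 1-[2,4-bis(benzyloxy)-3-bromo-6-methoxy-5-methylphenyl]butan-1-one
Conditions: NBS (1.05 equiv), MeCN, 0 °C to rt, dark
Reagents that add atoms: N-bromosuccinimide, O=C1CCC(=O)N1Br
Why: electrophilic aromatic bromination takes the only free ring carbon, which lies between two benzyloxy groups and para to the methoxy group.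

Step 10
Reactants: 13 1-[2,4-bis(benzyloxy)-3-bromo-6-methoxy-5-methylphenyl]butan-1-one; 7 allyltributylstannane
Product: 14 1-[2,4-bis(benzyloxy)-6-methoxy-5-methyl-3-(prop-2-en-1-yl)phenyl]butan-1-one
Conditions: Pd(P(t-Bu)3)2 (5 mol%), CsF (2 equiv), 1,4-dioxane, 90 °C
Reagents that add atoms: none
Why: Stille cross-coupling under the conditions of step 5 should allylate this doubly ortho-substituted aryl bromide in the same way.

Step 11
Reactants: 14 1-[2,4-bis(benzyloxy)-6-methoxy-5-methyl-3-(prop-2-en-1-yl)phenyl]butan-1-one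
Product: 16 2-[2,6-bis(benzyloxy)-3-butanoyl-4-methoxy-5-methylphenyl]acetaldehyde (aldehyde C), via diol 15 (not isolated)
Conditions: OsO4 (2 mol%), NaIO4 (4 equiv), 2,6-lutidine, 1,4-dioxane/H2O 3:1, rt
Reagents that add atoms: OsO4 (catalytic), O=[Os](=O)(=O)=O; NaIO4, [Na+].[O-]I(=O)(=O)=O
Why: Lemieux–Johnson oxidation as in step 6 cleaves the terminal alkene through diol 15 to the arylacetaldehyde.

Step 12
Reactants: 16 aldehyde C; 17 diethyl [(benzyloxy)methyl]phosphonate
Product: 19 diethyl {1-(benzyloxy)-3-[2,6-bis(benzyloxy)-3-butanoyl-4-methoxy-5-methylphenyl]-2-hydroxypropyl}phosphonate (mixture of racemic diastereomers), via lithiated phosphonate 18 (not isolated)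
Conditions: 17 (1.5 equiv), LiN(i-Pr)2, THF, −78 °C; then 16, −78 °C; AcOH, −78 °C
Reagents that add atoms: none
Why: addition of an alpha-alkoxy phosphonate carbanion to an aldehyde (the first half of a Horner–Wadsworth–Emmons reaction, halted by a cold acidic quench) should outrun attack on the doubly ortho-substituted aryl ketone; the two new stereocentres form unselectively and both are removed in steps 13 and 14.

Step 13
Reactants: 19 the beta-hydroxyphosphonate
Product: 20 diethyl {1-(benzyloxy)-3-[2,6-bis(benzyloxy)-3-butanoyl-4-methoxy-5-methylphenyl]-2-oxopropyl}phosphonate (racemic)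
Conditions: Dess–Martin periodinane (1.3 equiv), CH2Cl2, rt
Reagents that add atoms: none
Why: Dess–Martin oxidation of the secondary alcohol under neutral conditions converts both diastereomers into one racemic beta-ketophosphonate.

Step 14
Reactants: 20 the beta-ketophosphonate; 10 aldehyde A
Product: 21 (3Z)-3-(benzyloxy)-1-[2,6-bis(benzyloxy)-3-butanoyl-4-methoxy-5-methylphenyl]-5-[2,4-bis(benzyloxy)-3-butanoyl-6-methoxy-5-methylphenyl]pent-3-en-2-one
Conditions: activated Ba(OH)2 (0.8 equiv), THF/H2O 40:1, 0 °C to rt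
Reagents that add atoms: none
Why: Horner–Wadsworth–Emmons olefination with a mild base should spare the enolisable aldehyde and place the acyl group trans to the new substituent (Z by the priority of oxygen), the usual result for alpha-alkoxy ketophosphonates; any E isomer would lead to the same arene in step 17.

Step 15
Reactants: 21 the alpha-benzyloxy enone; 22 ethynylmagnesium bromide
Product: 23 (4Z)-4-(benzyloxy)-3-{[2,6-bis(benzyloxy)-3-butanoyl-4-methoxy-5-methylphenyl]methyl}-6-[2,4-bis(benzyloxy)-3-butanoyl-6-methoxy-5-methylphenyl]hex-4-en-1-yn-3-ol (racemic)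
Conditions: HC≡CMgBr (2.5 equiv), LaCl3·2LiCl (1.1 equiv), THF, −40 to 0 °C; then H2O
Reagents that add atoms: none
Why: 1,2-addition of an alkynyl Grignard reagent, with LaCl3·2LiCl suppressing enolisation of the benzylic ketone, should occur at the enone carbonyl because each butanoyl group is shielded by two ortho alkoxy groups; the new carbinol centre is racemic and is destroyed in step 17.

Step 16
Reactants: 23 the tertiary propargylic alcohol
Product: 24 (4Z)-4-(benzyloxy)-3-{[2,6-bis(benzyloxy)-3-butanoyl-4-methoxy-5-methylphenyl]methyl}-6-[2,4-bis(benzyloxy)-3-butanoyl-6-methoxy-5-methylphenyl]hex-4-en-1-yn-3-yl acetate (racemic)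
Conditions: Ac2O (3 equiv), Et3N, DMAP (0.5 equiv), CH2Cl2, rt
Reagents that add atoms: acetic anhydride, CC(=O)OC(C)=O
Why: DMAP-catalysed acylation of the tertiary propargylic alcohol installs the ester that migrates in step 17, under basic conditions that do not ionise the carbinol or hydrolyse the enol ether.

Step 17
Reactants: 24 the 3-acetoxy-4-benzyloxy-1,4-enyne; 25 carbon monoxide
Product: 28 3-(benzyloxy)-5-hydroxy-2-{[2,6-bis(benzyloxy)-3-butanoyl-4-methoxy-5-methylphenyl]methyl}-4-{[2,4-bis(benzyloxy)-3-butanoyl-6-methoxy-5-methylphenyl]methyl}phenyl acetate, via dienylketene 26 (not isolated), via cyclohexadienone 27 (not isolated)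
Conditions: [RhCl(CO)2]2 (5 mol%), CO (1 atm), ClCH2CH2Cl, 60 °C
Reagents that add atoms: none
Why: Proposed new method: coordination of monovalent rhodium to the alkyne lets the ester carbonyl oxygen add to the inner alkyne carbon, and collapse of the five-membered acyloxonium moves the ester by one carbon and leaves a rhodium carbene on the former CH terminus (1,2-acyloxy shift); CO insertion then gives dienylketene 26, which closes to dienone 27 and enolises to phenol 28. The closest known reaction type is the rhodium-catalysed (5+1) carbonylative benzannulation of 3-acyloxy-1,4-enynes to resorcinol monoesters, which has not been shown for a tertiary ester whose alkene is an enol ether. Ring B closes by a 6-pi electrocyclisation (formally 6-endo) in which the ketene carbon bonds to the enol ether carbon bearing the ring A arm, so both new ring bonds end at the carbon derived from CO. No stereocentre is created, since the racemic carbinol centre becomes sp2 during the acyloxy shift and the sp3 centre of 27 is lost on aromatisation. The step needs the 1,2-shift to win over the 1,3-shift to an allenyl acetate, which the unsubstituted alkyne terminus should secure, and it needs the triene to reach its reactive conformation, which the Z enol ether should secure by holding the ring A arm on the outside. The acetate ends on the carbon next to the only unsubstituted ring position, where step 19 needs it.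

Step 18
Reactants: 28 the ring B phenol acetate with five benzyl ethers
Product: 29 3,5-dihydroxy-2-[(3-butanoyl-2,6-dihydroxy-4-methoxy-5-methylphenyl)methyl]-4-[(3-butanoyl-2,4-dihydroxy-6-methoxy-5-methylphenyl)methyl]phenyl acetate
Conditions: H2 (1 atm), 10% Pd/C, EtOAc, rt
Reagents that add atoms: none
Why: hydrogenolysis of the five benzyl ethers over Pd/C in a neutral aprotic solvent should leave the aryl acetate and the hindered aryl ketones intact, and it removes every source of benzyl cations before the acidic step 19.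

Step 19
Reactants: 29 the polyphenol monoacetate
Product: 30 1-[3-({3-acetyl-5-[(3-butanoyl-2,6-dihydroxy-4-methoxy-5-methylphenyl)methyl]-2,4,6-trihydroxyphenyl}methyl)-2,6-dihydroxy-4-methoxy-5-methylphenyl]butan-1-one (CNP0184345.0)
Conditions: BF3·OEt2 (8 equiv), 1,4-dioxane, 60 °C; then H2O/MeOH
Reagents that add atoms: none
Why: Fries rearrangement promoted by BF3 should move the acetyl group from oxygen to the adjacent ring carbon, which is the only unsubstituted aromatic position in the molecule, with the chelated ortho-hydroxy ketone as the thermodynamic sink.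

**Compound list**

1 | 2-methylphloroglucinol | Cc1c(O)cc(O)cc1O | starting material
2 | butanoyl chloride | CCCC(=O)Cl | starting material
3 | 1-(2,4,6-trihydroxy-3-methylphenyl)butan-1-one | CCCC(=O)c1c(O)c(C)c(O)cc1O | intermediate
4 | 1-(2,6-dihydroxy-4-methoxy-3-methylphenyl)butan-1-one (aspidinol) | CCCC(=O)c1c(O)c(C)c(OC)cc1O | intermediate
5 | 1-[2,6-bis(benzyloxy)-4-methoxy-3-methylphenyl]butan-1-one | CCCC(=O)c1c(OCc2ccccc2)c(C)c(OC)cc1OCc1ccccc1 | intermediate
6 | 1-[2,6-bis(benzyloxy)-3-bromo-4-methoxy-5-methylphenyl]butan-1-one | CCCC(=O)c1c(OCc2ccccc2)c(C)c(OC)c(Br)c1OCc1ccccc1 | intermediate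
7 | allyltributylstannane | C=CC[Sn](CCCC)(CCCC)CCCC | starting material
8 | 1-[2,6-bis(benzyloxy)-4-methoxy-3-methyl-5-(prop-2-en-1-yl)phenyl]butan-1-one | CCCC(=O)c1c(OCc2ccccc2)c(C)c(OC)c(CC=C)c1OCc1ccccc1 | intermediate
9 | 1-[2,6-bis(benzyloxy)-3-(2,3-dihydroxypropyl)-4-methoxy-5-methylphenyl]butan-1-one (racemic, not isolated) | CCCC(=O)c1c(OCc2ccccc2)c(C)c(OC)c(CC(O)CO)c1OCc1ccccc1 | intermediate
10 | 2-[2,4-bis(benzyloxy)-3-butanoyl-6-methoxy-5-methylphenyl]acetaldehyde (aldehyde A) | CCCC(=O)c1c(OCc2ccccc2)c(C)c(OC)c(CC=O)c1OCc1ccccc1 | intermediate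
11 | 1-[4,6-bis(benzyloxy)-2-hydroxy-3-methylphenyl]butan-1-one | CCCC(=O)c1c(O)c(C)c(OCc2ccccc2)cc1OCc1ccccc1 | intermediate
12 | 1-[4,6-bis(benzyloxy)-2-methoxy-3-methylphenyl]butan-1-one | CCCC(=O)c1c(OC)c(C)c(OCc2ccccc2)cc1OCc1ccccc1 | intermediate
13 | 1-[2,4-bis(benzyloxy)-3-bromo-6-methoxy-5-methylphenyl]butan-1-one | CCCC(=O)c1c(OC)c(C)c(OCc2ccccc2)c(Br)c1OCc1ccccc1 | intermediate
14 | 1-[2,4-bis(benzyloxy)-6-methoxy-5-methyl-3-(prop-2-en-1-yl)phenyl]butan-1-one | CCCC(=O)c1c(OC)c(C)c(OCc2ccccc2)c(CC=C)c1OCc1ccccc1 | intermediate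
15 | 1-[2,4-bis(benzyloxy)-3-(2,3-dihydroxypropyl)-6-methoxy-5-methylphenyl]butan-1-one (racemic, not isolated) | CCCC(=O)c1c(OC)c(C)c(OCc2ccccc2)c(CC(O)CO)c1OCc1ccccc1 | intermediate
16 | 2-[2,6-bis(benzyloxy)-3-butanoyl-4-methoxy-5-methylphenyl]acetaldehyde (aldehyde C) | CCCC(=O)c1c(OC)c(C)c(OCc2ccccc2)c(CC=O)c1OCc1ccccc1 | intermediate
17 | diethyl [(benzyloxy)methyl]phosphonate | CCOP(=O)(COCc1ccccc1)OCC | starting material
18 | diethyl [(benzyloxy)(lithio)methyl]phosphonate (not isolated) | CCOP(=O)(OCC)C([Li])OCc1ccccc1 | intermediate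
19 | diethyl {1-(benzyloxy)-3-[2,6-bis(benzyloxy)-3-butanoyl-4-methoxy-5-methylphenyl]-2-hydroxypropyl}phosphonate (mixture of racemic diastereomers) | CCOP(=O)(OCC)C(OCc1ccccc1)C(O)Cc1c(OCc2ccccc2)c(C)c(OC)c(C(=O)CCC)c1OCc1ccccc1 | intermediate
20 | diethyl {1-(benzyloxy)-3-[2,6-bis(benzyloxy)-3-butanoyl-4-methoxy-5-methylphenyl]-2-oxopropyl}phosphonate (racemic) | CCOP(=O)(OCC)C(OCc1ccccc1)C(=O)Cc1c(OCc2ccccc2)c(C)c(OC)c(C(=O)CCC)c1OCc1ccccc1 | intermediate
21 | (3Z)-3-(benzyloxy)-1-[2,6-bis(benzyloxy)-3-butanoyl-4-methoxy-5-methylphenyl]-5-[2,4-bis(benzyloxy)-3-butanoyl-6-methoxy-5-methylphenyl]pent-3-en-2-one | O=C(Cc1c(OCc2ccccc2)c(C)c(OC)c(C(=O)CCC)c1OCc1ccccc1)/C(OCc1ccccc1)=C/Cc1c(OC)c(C)c(OCc2ccccc2)c(C(=O)CCC)c1OCc1ccccc1 | intermediate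
22 | ethynylmagnesium bromide | C#C[Mg]Br | starting material
23 | (4Z)-4-(benzyloxy)-3-{[2,6-bis(benzyloxy)-3-butanoyl-4-methoxy-5-methylphenyl]methyl}-6-[2,4-bis(benzyloxy)-3-butanoyl-6-methoxy-5-methylphenyl]hex-4-en-1-yn-3-ol (racemic) | C#CC(O)(Cc1c(OCc2ccccc2)c(C)c(OC)c(C(=O)CCC)c1OCc1ccccc1)/C(OCc1ccccc1)=C/Cc1c(OC)c(C)c(OCc2ccccc2)c(C(=O)CCC)c1OCc1ccccc1 | intermediate
24 | (4Z)-4-(benzyloxy)-3-{[2,6-bis(benzyloxy)-3-butanoyl-4-methoxy-5-methylphenyl]methyl}-6-[2,4-bis(benzyloxy)-3-butanoyl-6-methoxy-5-methylphenyl]hex-4-en-1-yn-3-yl acetate (racemic) | C#CC(OC(C)=O)(Cc1c(OCc2ccccc2)c(C)c(OC)c(C(=O)CCC)c1OCc1ccccc1)/C(OCc1ccccc1)=C/Cc1c(OC)c(C)c(OCc2ccccc2)c(C(=O)CCC)c1OCc1ccccc1 | intermediate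
25 | carbon monoxide | [C-]#[O+] | starting material
26 | dienylketene: 3-acetoxy-5-(benzyloxy)-4-(ring C arylmethyl)-7-(ring A aryl)hepta-1,3,5-trien-1-one with the ketene carbon and the enol ether carbon cis on the central alkene (not isolated) | O=C=C/C(OC(C)=O)=C(Cc1c(OCc2ccccc2)c(C)c(OC)c(C(=O)CCC)c1OCc1ccccc1)\C(OCc1ccccc1)=C\Cc1c(OC)c(C)c(OCc2ccccc2)c(C(=O)CCC)c1OCc1ccccc1 | intermediate
27 | cyclohexadienone: 3-acetoxy-5-(benzyloxy)-4-(ring C arylmethyl)-6-(ring A arylmethyl)cyclohexa-2,4-dien-1-one (racemic, not isolated) | CC(=O)OC1=CC(=O)C(Cc2c(OC)c(C)c(OCc3ccccc3)c(C(=O)CCC)c2OCc2ccccc2)C(OCc2ccccc2)=C1Cc1c(OCc2ccccc2)c(C)c(OC)c(C(=O)CCC)c1OCc1ccccc1 | intermediate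
28 | 3-(benzyloxy)-5-hydroxy-2-{[2,6-bis(benzyloxy)-3-butanoyl-4-methoxy-5-methylphenyl]methyl}-4-{[2,4-bis(benzyloxy)-3-butanoyl-6-methoxy-5-methylphenyl]methyl}phenyl acetate | CC(=O)Oc1cc(O)c(Cc2c(OC)c(C)c(OCc3ccccc3)c(C(=O)CCC)c2OCc2ccccc2)c(OCc2ccccc2)c1Cc1c(OCc2ccccc2)c(C)c(OC)c(C(=O)CCC)c1OCc1ccccc1 | intermediate
29 | 3,5-dihydroxy-2-[(3-butanoyl-2,6-dihydroxy-4-methoxy-5-methylphenyl)methyl]-4-[(3-butanoyl-2,4-dihydroxy-6-methoxy-5-methylphenyl)methyl]phenyl acetate | CC(=O)Oc1cc(O)c(Cc2c(OC)c(C)c(O)c(C(=O)CCC)c2O)c(O)c1Cc1c(O)c(C)c(OC)c(C(=O)CCC)c1O | intermediate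
30 | 1-[3-({3-acetyl-5-[(3-butanoyl-2,6-dihydroxy-4-methoxy-5-methylphenyl)methyl]-2,4,6-trihydroxyphenyl}methyl)-2,6-dihydroxy-4-methoxy-5-methylphenyl]butan-1-one (CNP0184345.0) | CCCC(=O)c1c(O)c(C)c(OC)c(Cc2c(O)c(Cc3c(O)c(C)c(OC)c(C(=O)CCC)c3O)c(O)c(C(C)=O)c2O)c1O | target

**Step count**

Total: 19 steps. Longest linear sequence: 14 steps (step 1, steps 7 to 13, steps 14 to 19).

**Steps most likely to fail**

1. Step 17 (proposed new method). The crowded tertiary ester may ionise or undergo the 1,3-acyloxy shift to an allenyl acetate in place of the 1,2-shift, or the enol ether may bind the catalyst, so that no carbonylative ring closure takes place. The fallback leaves the ring construction and joins preformed rings by known Mannich base and quinone methide chemistry; it sets out from 4 and 12 and comes back to the route at 30. Aspidinol 4 would be condensed with aqueous formaldehyde and dimethylamine in ethanol to the Mannich base 1-{3-[(dimethylamino)methyl]-2,6-dihydroxy-4-methoxy-5-methylphenyl}butan-1-one F1. Heating F1 with an excess of commercial 2,4,6-trihydroxyacetophenone in 1,4-dioxane should give, through the ortho-quinone methide, the mixed diarylmethane 1-{3-[(3-acetyl-2,4,6-trihydroxyphenyl)methyl]-2,6-dihydroxy-4-methoxy-5-methylphenyl}butan-1-one F2. In parallel, ether 12 would be hydrogenolysed (H2, Pd/C, EtOAc) to 1-(4,6-dihydroxy-2-methoxy-3-methylphenyl)butan-1-one F3 and converted in the same way to the Mannich base 1-{3-[(dimethylamino)methyl]-2,4-dihydroxy-6-methoxy-5-methylphenyl}butan-1-one F4. Heating F2 with F4 should alkylate the last free carbon of the acetylphloroglucinol ring and give 30.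

2. Step 15. The basic acetylide may deprotonate the benzylic methylene next to the ketone instead of adding, or may attack one of the aryl ketones. The fallback replaces the stoichiometric carbanion by fluoride-catalysed transfer of an alkynyl group from silicon; it sets out from 21 and comes back at 23. Enone 21 would be treated with bis(trimethylsilyl)acetylene and catalytic Bu4NF in THF at 0 °C, which should give the doubly silylated adduct, the O-trimethylsilyl ether of 23 carrying a trimethylsilyl group on the alkyne terminus F5. K2CO3 in methanol would then remove both silyl groups and give 23.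

3. Step 19. The acid may cleave or scramble the diarylmethane bridges of the not yet acylated ring B, or the acetyl group may move between oxygens without reaching carbon. The fallback installs the acetyl group by cross-coupling while all phenols but one are still benzylated; it sets out from 28 and comes back at 30. Phenol 28 would be brominated with NBS in CH2Cl2 at −20 °C at its only free ring carbon to give 3-(benzyloxy)-6-bromo-5-hydroxy-2,4-bis(arylmethyl)phenyl acetate F6. Stille coupling with tributyl(1-ethoxyvinyl)stannane (PdCl2(PPh3)2, 1,4-dioxane, 90 °C) should give the 6-(1-ethoxyethenyl) compound F7, and 1 M HCl in THF would hydrolyse it to the 6-acetyl compound F8. K2CO3 in methanol at 0 °C would cleave the aryl acetate to the pentabenzyl ether of the target F9, and hydrogenolysis (H2, Pd/C, EtOAc) would give 30.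

**Further compounds**

F1 | step 17 | 1-{3-[(dimethylamino)methyl]-2,6-dihydroxy-4-methoxy-5-methylphenyl}butan-1-one | CCCC(=O)c1c(O)c(C)c(OC)c(CN(C)C)c1O
F2 | step 17 | 1-{3-[(3-acetyl-2,4,6-trihydroxyphenyl)methyl]-2,6-dihydroxy-4-methoxy-5-methylphenyl}butan-1-one | CCCC(=O)c1c(O)c(C)c(OC)c(Cc2c(O)cc(O)c(C(C)=O)c2O)c1O
F3 | step 17 | 1-(4,6-dihydroxy-2-methoxy-3-methylphenyl)butan-1-one | CCCC(=O)c1c(OC)c(C)c(O)cc1O
F4 | step 17 | 1-{3-[(dimethylamino)methyl]-2,4-dihydroxy-6-methoxy-5-methylphenyl}butan-1-one | CCCC(=O)c1c(OC)c(C)c(O)c(CN(C)C)c1O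
F5 | step 15 | O-trimethylsilyl ether of 23 with a trimethylsilyl group on the alkyne terminus (racemic, Z) | C[Si](C)(C)C#CC(O[Si](C)(C)C)(Cc1c(OCc2ccccc2)c(C)c(OC)c(C(=O)CCC)c1OCc1ccccc1)/C(OCc1ccccc1)=C/Cc1c(OC)c(C)c(OCc2ccccc2)c(C(=O)CCC)c1OCc1ccccc1
F6 | step 19 | 3-(benzyloxy)-6-bromo-5-hydroxy-2-{[2,6-bis(benzyloxy)-3-butanoyl-4-methoxy-5-methylphenyl]methyl}-4-{[2,4-bis(benzyloxy)-3-butanoyl-6-methoxy-5-methylphenyl]methyl}phenyl acetate | CC(=O)Oc1c(Br)c(O)c(Cc2c(OC)c(C)c(OCc3ccccc3)c(C(=O)CCC)c2OCc2ccccc2)c(OCc2ccccc2)c1Cc1c(OCc2ccccc2)c(C)c(OC)c(C(=O)CCC)c1OCc1ccccc1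
F7 | step 19 | 6-(1-ethoxyethenyl) analogue of F6 | C=C(OCC)c1c(O)c(Cc2c(OC)c(C)c(OCc3ccccc3)c(C(=O)CCC)c2OCc2ccccc2)c(OCc2ccccc2)c(Cc2c(OCc3ccccc3)c(C)c(OC)c(C(=O)CCC)c2OCc2ccccc2)c1OC(C)=O
F8 | step 19 | 6-acetyl analogue of F6 | CC(=O)c1c(O)c(Cc2c(OC)c(C)c(OCc3ccccc3)c(C(=O)CCC)c2OCc2ccccc2)c(OCc2ccccc2)c(Cc2c(OCc3ccccc3)c(C)c(OC)c(C(=O)CCC)c2OCc2ccccc2)c1OC(C)=O
F9 | step 19 | pentabenzyl ether of 30 (ring B 4-O-benzyl; rings A and C each di-O-benzyl) | CC(=O)c1c(O)c(Cc2c(OC)c(C)c(OCc3ccccc3)c(C(=O)CCC)c2OCc2ccccc2)c(OCc2ccccc2)c(Cc2c(OCc3ccccc3)c(C)c(OC)c(C(=O)CCC)c2OCc2ccccc2)c1O
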